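**Retrosynthetic overview**
1. Target 23 ⇒ aroylation of the C6 hydroxyl of diol 19 by palladium-catalysed carbonylative esterification (4-iodophenol unit + CO); the angelate is installed early and carried through.
2. 19 ⇒ hydroxyl-directed reduction of hydroazulenone 18 ⇒ semipinacol 1,2-shift of C1 from C6 to C5 in cis-decalin epoxy alcohol 16 (the cyclohexane contracts to the cyclopentane while the cyclohexene expands to the cycloheptene; C4–OH, C5–H and C6=O arise together).
3. 16 ⇒ directed epoxidation of 15 ⇒ ring-closing metathesis of allyl/methallyl diene 14 ⇒ methallyl addition to enone 11.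
4. 11 ⇒ alkylative 1,3-carbonyl transposition of hydroxy enone 5 ⇒ copper-catalysed desymmetrizing borylation/oxidation of dienone 3 (sets C1 and C2).
5. 3 ⇒ oxidative dearomatizing allylation of p-cresol. Ring order: six-membered ring A (from the arene) → six-membered ring B (metathesis) → five- and seven-membered rings together (rearrangement).

Atom labels: the daucane numbering of the target is used for every intermediate (C1 quaternary carbon with CH3; C2 O-angeloyl; C3; C4 isopropyl carbinol; C5 ring-fusion CH; C6 O-aroyl; C7; C8 with CH3; C9; C10); β is the face of the C1 methyl.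

Assumption: the sense of induction of the chiral copper catalyst in step 2 is not predicted here; the ligand antipode that gives (4R,5R)-5 is chosen by experiment.

**Step 1**
Reactants: 1 p-cresol (4-methylphenol); 2 allyltrimethylsilane
Product: 3 4-methyl-4-(prop-2-en-1-yl)cyclohexa-2,5-dien-1-one
Conditions: PhI(OAc)2, (CF3)2CHOH, 0 °C
Reagents that add atoms: none
Why: Oxidative dearomatization of the phenol to a phenoxenium ion that is trapped at the para carbon by the allylsilane (Hosomi–Sakurai-type para-allylation), giving the prochiral quaternary carbon C1 with no stereocentre yet.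

**Step 2**
Reactants: 3 4-methyl-4-(prop-2-en-1-yl)cyclohexa-2,5-dien-1-one
Product: 5 (4R,5R)-5-hydroxy-4-methyl-4-(prop-2-en-1-yl)cyclohex-2-en-1-one, via β-boryl ketone 4 (not isolated)
Conditions: CuCl (5 mol %), (R,R)-QuinoxP* (6 mol %), NaOtBu (10 mol %), B2pin2 (1.05 equiv), MeOH, THF, 0 °C; then NaBO3·4H2O, THF–H2O, rt
Reagents that add atoms: sodium perborate, O[B-]1(O)OO[B-](O)(O)OO1.[Na+].[Na+]
Why: Copper-catalysed enantioselective conjugate borylation desymmetrizes the dienone (the chiral copper–boryl picks one enantiotopic enone and adds anti to the larger allyl group) and stereoretentive C–B oxidation gives the C2 hydroxyl cis to the C1 methyl, so C2 and quaternary C1 are both set here.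

**Step 3**
Reactants: 5 (4R,5R)-5-hydroxy-4-methyl-4-(prop-2-en-1-yl)cyclohex-2-en-1-one; 6 isopropylmagnesium chloride
Product: 7 (1R,4R,5R)-4-methyl-1-(propan-2-yl)-4-(prop-2-en-1-yl)cyclohex-2-ene-1,5-diol
Conditions: LaCl3·2LiCl (0.3 equiv), 6 (2.3 equiv), THF, 0 °C; aq. NH4Cl
Reagents that add atoms: none
Why: Lanthanum-promoted 1,2-addition of the Grignard reagent to the enone carbonyl (the alkoxide formed first protects the β-hydroxy ketone from elimination); the new carbinol centre, drawn as the isomer from attack anti to the C2 alkoxide, is erased in step 5.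

**Step 4**
Reactants: 7 (1R,4R,5R)-4-methyl-1-(propan-2-yl)-4-(prop-2-en-1-yl)cyclohex-2-ene-1,5-diol; 8 angelic acid ((2Z)-2-methylbut-2-enoic acid)
Product: 10 (1R,2R,5R)-5-hydroxy-2-methyl-5-(propan-2-yl)-2-(prop-2-en-1-yl)cyclohex-3-en-1-yl (2Z)-2-methylbut-2-enoate, via mixed anhydride 9 (not isolated)
Conditions: 8, 2,4,6-trichlorobenzoyl chloride, Et3N, toluene, rt; then 7, DMAP (cat.), 50 °C
Reagents that add atoms: none
Why: Yamaguchi esterification acylates only the secondary C2 hydroxyl (the tertiary allylic hydroxyl is inert) and is mild enough to keep the Z geometry of the angelate.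

**Step 5**
Reactants: 10 (1R,2R,5R)-5-hydroxy-2-methyl-5-(propan-2-yl)-2-(prop-2-en-1-yl)cyclohex-3-en-1-yl (2Z)-2-methylbut-2-enoate
Product: 11 (1R,2S)-2-methyl-3-oxo-5-(propan-2-yl)-2-(prop-2-en-1-yl)cyclohex-4-en-1-yl (2Z)-2-methylbut-2-enoate
Conditions: IBX, DMSO, 55 °C
Reagents that add atoms: 2-iodoxybenzoic acid (IBX), O=C1OI(=O)(O)c2ccccc12
Why: Oxidative 1,3-transposition of the tertiary allylic alcohol (Dauben–Babler-type rearrangement through the allylic iodinane ester) moves the oxygen to C6 and leaves the isopropyl group on the enone β-carbon C4.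

**Step 6**
Reactants: 11 (1R,2S)-2-methyl-3-oxo-5-(propan-2-yl)-2-(prop-2-en-1-yl)cyclohex-4-en-1-yl (2Z)-2-methylbut-2-enoate; 12 3-bromo-2-methylprop-1-ene (methallyl bromide)
Product: 14 (1R,2S,3S)-3-hydroxy-2-methyl-3-(2-methylprop-2-en-1-yl)-5-(propan-2-yl)-2-(prop-2-en-1-yl)cyclohex-4-en-1-yl (2Z)-2-methylbut-2-enoate, via methallylzinc bromide 13 (not isolated)
Conditions: Zn dust, THF–sat. aq. NH4Cl, 0 °C → rt
Reagents that add atoms: none
Why: Barbier (Luche) allylation adds 1,2 to the ketone without touching the ester; in the sofa conformer with the C2 ester equatorial the C1 methyl is pseudo-axial and blocks the β face, so methallyl enters α (cis to the allyl group) and the C6 hydroxyl ends β.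

**Step 7**
Reactants: 14 (1R,2S,3S)-3-hydroxy-2-methyl-3-(2-methylprop-2-en-1-yl)-5-(propan-2-yl)-2-(prop-2-en-1-yl)cyclohex-4-en-1-yl (2Z)-2-methylbut-2-enoate
Product: 15 (1R,4aS,8aS)-4a-hydroxy-6,8a-dimethyl-3-(propan-2-yl)-1,2,4a,5,8,8a-hexahydronaphthalen-1-yl (2Z)-2-methylbut-2-enoate (cis-decalin; OH, angular CH3 and ester all β)
Conditions: second-generation Grubbs catalyst (3 mol %), CH2Cl2, 40 °C
Reagents that add atoms: none
Why: Ring-closing metathesis of the cis allyl and methallyl groups closes ring B with the trisubstituted C8=C9 alkene; the ring alkene and the angelate do not take part.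

**Step 8**
Reactants: 15 (1R,4aS,8aS)-4a-hydroxy-6,8a-dimethyl-3-(propan-2-yl)-1,2,4a,5,8,8a-hexahydronaphthalen-1-yl (2Z)-2-methylbut-2-enoate
Product: 16 the C4–C5 β-epoxide of 15 (epoxide oxygen cis to the C6 hydroxyl, C1 methyl and C2 ester)
Conditions: VO(acac)2 (3 mol %), tBuOOH, toluene, 0 °C → rt
Reagents that add atoms: tert-butyl hydroperoxide, CC(C)(C)OO
Why: Hydroxyl-directed vanadium-catalysed epoxidation delivers oxygen syn to the C6 hydroxyl and is faster for the allylic C4=C5 alkene than for the homoallylic C8=C9 alkene, setting the C4–O and C5–O bonds on the β face.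

**Step 9**
Reactants: 16 the C4–C5 β-epoxide of 15
Product: 18 (1R,2R,4R,5R)-4-hydroxy-6-oxodauc-8-en-2-yl (2Z)-2-methylbut-2-enoate (trans-fused; 2β-ester, 4β-OH, 5α-H), via aluminium alkoxide 17 (not isolated)
Conditions: Me3Al (1.1 equiv), 2,6-di-tert-butyl-4-methylphenol (2.2 equiv), toluene, rt; then 16, −78 → 0 °C; aq. Rochelle salt
Reagents that add atoms: none
Why: Proposed new method: a tethered-Lewis-acid semipinacol in which the C6 hydroxyl is bound covalently (loss of methane) to a bulky, non-nucleophilic aluminium bis(aryloxide) that can reach the cis epoxide oxygen only in a five-membered chelate on the C5 side, so that C5–O scission is coupled to the alkoxide push and to the 1,2-shift of the fully substituted C1 from C6 to C5 anti to the breaking bond (inversion at C5 gives 5α-H, the C4–O bond is kept as the 4β tertiary alcohol, C6 becomes the ketone, ring A contracts to the cyclopentane and ring B expands to the cycloheptene), while unassisted ionization at the tertiary C4 is disfavoured in toluene without an external acid; the closest known reaction type is the tin- or titanium-tetrachloride-promoted semipinacol ring contraction of cis-2,3-epoxycyclohexan-1-ols to 2-hydroxycyclopentyl ketones and organoaluminium-promoted epoxy alcohol rearrangements, not yet shown for a trisubstituted epoxide that must open at its less substituted carbon.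

**Step 10**
Reactants: 18 (1R,2R,4R,5R)-4-hydroxy-6-oxodauc-8-en-2-yl (2Z)-2-methylbut-2-enoate
Product: 19 (1R,2R,4R,5S,6S)-4,6-dihydroxydauc-8-en-2-yl (2Z)-2-methylbut-2-enoate (4β,6α-diol)
Conditions: Me4NBH(OAc)3, MeCN–AcOH, −25 °C
Reagents that add atoms: none
Why: Evans–Saksena hydroxyl-directed reduction: the acetoxyborohydride bound to the 4β-oxygen delivers hydride intramolecularly to the β face of the C6 ketone, giving the 6α-alcohol (1,3-anti diol) under conditions too mild to conjugate the β,γ-enone or epimerize C5.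

**Step 11**
Reactants: 20 4-iodophenol
Product: 21 tert-butyl(4-iodophenoxy)dimethylsilane
Conditions: TBSCl, imidazole, DMF, rt
Reagents that add atoms: tert-butyldimethylsilyl chloride, CC(C)(C)[Si](C)(C)Cl
Why: Standard silylation masks the phenol so that it cannot act as the nucleophile in the carbonylation.

**Step 12**
Reactants: 19 (1R,2R,4R,5S,6S)-4,6-dihydroxydauc-8-en-2-yl (2Z)-2-methylbut-2-enoate; 21 tert-butyl(4-iodophenoxy)dimethylsilane
Product: 23 (1R,2R,4R,5S,6S)-4-hydroxy-6-(4-hydroxybenzoyloxy)dauc-8-en-2-yl (2Z)-2-methylbut-2-enoate (target), via silyl-protected ester 22 (not isolated)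
Conditions: 21 (2 equiv), Pd(OAc)2 (5 mol %), Xantphos (6 mol %), CO (1 atm), Et3N, toluene, 80 °C; then HF·pyridine, THF, 0 °C
Reagents that add atoms: carbon monoxide, [C-]#[O+]
Why: Palladium-catalysed alkoxycarbonylation (oxidative addition of the aryl iodide, CO insertion, alcoholysis of the acyl–palladium by the secondary C6 hydroxyl; the tertiary C4 hydroxyl is inert) builds the aroyl ester with retention at C6, and fluoride then frees the phenol without touching the esters.

**Compound list**
1 | p-cresol | Cc1ccc(O)cc1 | starting material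
2 | allyltrimethylsilane | C=CC[Si](C)(C)C | starting material
3 | 4-methyl-4-(prop-2-en-1-yl)cyclohexa-2,5-dien-1-one | C=CCC1(C)C=CC(=O)C=C1 | intermediate
4 | (4S,5R)-4-methyl-4-(prop-2-en-1-yl)-5-(4,4,5,5-tetramethyl-1,3,2-dioxaborolan-2-yl)cyclohex-2-en-1-one (boron cis to methyl; not isolated) | CC1(C)OB(OC1(C)C)[C@@H]2CC(=O)C=C[C@@]2(C)CC=C | intermediate
5 | (4R,5R)-5-hydroxy-4-methyl-4-(prop-2-en-1-yl)cyclohex-2-en-1-one | O[C@@H]1CC(=O)C=C[C@@]1(C)CC=C | intermediate
6 | isopropylmagnesium chloride | CC(C)[Mg]Cl | starting material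
7 | (1R,4R,5R)-4-methyl-1-(propan-2-yl)-4-(prop-2-en-1-yl)cyclohex-2-ene-1,5-diol | O[C@@H]1C[C@@](O)(C(C)C)C=C[C@@]1(C)CC=C | intermediate
8 | angelic acid | C/C=C(/C)C(=O)O | starting material
9 | angelic 2,4,6-trichlorobenzoic anhydride (not isolated) | C/C=C(/C)C(=O)OC(=O)c1c(Cl)cc(Cl)cc1Cl | intermediate
10 | (1R,2R,5R)-5-hydroxy-2-methyl-5-(propan-2-yl)-2-(prop-2-en-1-yl)cyclohex-3-en-1-yl (2Z)-2-methylbut-2-enoate | C/C=C(/C)C(=O)O[C@@H]1C[C@@](O)(C(C)C)C=C[C@@]1(C)CC=C | intermediate
11 | (1R,2S)-2-methyl-3-oxo-5-(propan-2-yl)-2-(prop-2-en-1-yl)cyclohex-4-en-1-yl (2Z)-2-methylbut-2-enoate | C/C=C(/C)C(=O)O[C@@H]1CC(C(C)C)=CC(=O)[C@@]1(C)CC=C | intermediate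
12 | 3-bromo-2-methylprop-1-ene | CC(=C)CBr | starting material
13 | (2-methylprop-2-en-1-yl)zinc bromide (not isolated) | CC(=C)C[Zn]Br | intermediate
14 | (1R,2S,3S)-3-hydroxy-2-methyl-3-(2-methylprop-2-en-1-yl)-5-(propan-2-yl)-2-(prop-2-en-1-yl)cyclohex-4-en-1-yl (2Z)-2-methylbut-2-enoate | C/C=C(/C)C(=O)O[C@@H]1CC(C(C)C)=C[C@@](O)(CC(C)=C)[C@@]1(C)CC=C | intermediate
15 | (1R,4aS,8aS)-4a-hydroxy-6,8a-dimethyl-3-(propan-2-yl)-1,2,4a,5,8,8a-hexahydronaphthalen-1-yl (2Z)-2-methylbut-2-enoate | C/C=C(/C)C(=O)O[C@@H]1CC(C(C)C)=C[C@@]2(O)CC(C)=CC[C@]21C | intermediate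
16 | C4–C5 β-epoxide of 15 (epoxide O, C6–OH, C1–CH3 and C2 ester all β) | C/C=C(/C)C(=O)O[C@@H]1C[C@]2(C(C)C)O[C@@H]2[C@@]3(O)CC(C)=CC[C@]31C | intermediate
17 | bis(2,6-di-tert-butyl-4-methylphenoxy)aluminium C6-alkoxide of 16 (not isolated) | C/C=C(/C)C(=O)O[C@@H]1C[C@]2(C(C)C)O[C@@H]2[C@@]3(O[Al](Oc4c(C(C)(C)C)cc(C)cc4C(C)(C)C)Oc4c(C(C)(C)C)cc(C)cc4C(C)(C)C)CC(C)=CC[C@]31C | intermediate
18 | (1R,2R,4R,5R)-4-hydroxy-6-oxodauc-8-en-2-yl (2Z)-2-methylbut-2-enoate | C/C=C(/C)C(=O)O[C@@H]1C[C@@](O)(C(C)C)[C@@H]2C(=O)CC(C)=CC[C@]21C | intermediate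
19 | (1R,2R,4R,5S,6S)-4,6-dihydroxydauc-8-en-2-yl (2Z)-2-methylbut-2-enoate | C/C=C(/C)C(=O)O[C@@H]1C[C@@](O)(C(C)C)[C@@H]2[C@@H](O)CC(C)=CC[C@]21C | intermediate
20 | 4-iodophenol | Oc1ccc(I)cc1 | starting material
21 | tert-butyl(4-iodophenoxy)dimethylsilane | CC(C)(C)[Si](C)(C)Oc1ccc(I)cc1 | intermediate
22 | O-tert-butyldimethylsilyl ether of 23 at the phenol (not isolated) | C/C=C(/C)C(=O)O[C@@H]1C[C@@](O)(C(C)C)[C@@H]2[C@@H](OC(=O)c3ccc(O[Si](C)(C)C(C)(C)C)cc3)CC(C)=CC[C@]21C | intermediate
23 | (1R,2R,4R,5S,6S)-4-hydroxy-6-(4-hydroxybenzoyloxy)dauc-8-en-2-yl (2Z)-2-methylbut-2-enoate | C/C=C(/C)C(=O)O[C@@H]1C[C@@](O)(C(C)C)[C@@H]2[C@@H](OC(=O)c3ccc(O)cc3)CC(C)=CC[C@]21C | target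

**Step count**
Total: 12 steps. Longest linear sequence: 11 steps (steps 1–10 and 12, from p-cresol).

**Three steps most likely to fail**

Step 9 (the proposed new step). The danger is ionization at the tertiary C4–O bond (hydride shift to a C5 ketone, or elimination) or migration of C7 instead of C1. The fallback uses known chemistry and sets out from decalin dienol 15, leaving out steps 8 and 9. Hydroxyl-directed dihydroxylation with stoichiometric OsO4·TMEDA (CH2Cl2, −78 °C) puts both oxygens on the β face of the allylic C4=C5 alkene and gives the 4β,5β,6β-triol of 15 F1. MsCl and Et3N sulfonylate only the secondary C5 hydroxyl to give the C5 methanesulfonate of that triol F2. Et3Al (CH2Cl2, −78 °C) then triggers the classical pinacol-type rearrangement of a β-sulfonyloxy alcohol: in the chair with the C5 mesylate equatorial the C6–C1 bond is antiperiplanar to it, C1 migrates with inversion at C5, and the route is rejoined at hydroxy ketone 18. The weak point of this fallback is the selectivity of the osmylation against the C8=C9 alkene.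

Step 2. The methyl and allyl groups differ little in size, so the facial selectivity (hydroxyl cis to methyl) may be modest, and a second borylation of the remaining enone can compete. The fallback sets out from dienone 3: amine-salt-catalysed asymmetric nucleophilic epoxidation of one enone (9-amino-9-deoxy-epi-quinine trifluoroacetate, aqueous H2O2, dioxane) gives the 2β,3β-epoxy enone (2,3-epoxy-4-methyl-4-(prop-2-en-1-yl)cyclohex-5-en-1-one, epoxide oxygen cis to methyl) F3. Organoselenium-mediated reductive cleavage of the Cα–O bond of the epoxy ketone ((PhSe)2, NaBH4, AcOH, EtOH, 0 °C) then gives the β-hydroxy ketone and rejoins the route at 5.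

Step 12. The C6 hydroxyl is a hindered secondary alcohol used as the limiting partner in the carbonylation, so conversion may be low. The fallback sets out from aryl iodide 21: iodine–lithium exchange (n-BuLi, THF, −78 °C) and quenching with CO2 give 4-(tert-butyldimethylsilyloxy)benzoic acid F4. Yamaguchi esterification of diol 19 with this acid (2,4,6-trichlorobenzoyl chloride, Et3N, DMAP, toluene) gives the silyl-protected ester and rejoins the route at 22, which is desilylated with HF·pyridine as in step 12 to give 23.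

**Further compounds**
F1 | step 9 | 4β,5β,6β-triol of 15 ((2Z)-2-methylbut-2-enoate retained at C2) | C/C=C(/C)C(=O)O[C@@H]1C[C@@](O)(C(C)C)[C@H](O)[C@@]2(O)CC(C)=CC[C@]21C
F2 | step 9 | C5 methanesulfonate of triol F1 | C/C=C(/C)C(=O)O[C@@H]1C[C@@](O)(C(C)C)[C@H](OS(C)(=O)=O)[C@@]2(O)CC(C)=CC[C@]21C
F3 | step 2 | 2β,3β-epoxy enone: 2,3-epoxy-4-methyl-4-(prop-2-en-1-yl)cyclohex-5-en-1-one, epoxide oxygen cis to methyl | O1[C@@H]2[C@H]1C(=O)C=C[C@@]2(C)CC=C
F4 | step 12 | 4-(tert-butyldimethylsilyloxy)benzoic acid | CC(C)(C)[Si](C)(C)Oc1ccc(cc1)C(=O)O
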